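The data were generated by integration for substances that don't exist, and the scatter is random.

The trap I met was to take a flat curve for an equilibrium. Thursday's run flattened at 19.35 mM of target from 50.0 mM of starting material, the limiting reagent by charge. An equilibrium pushes back on added target, so Saturday's run, the same charge with target added, served as the test. Its net gain over Thursday's read 1.03, where one marks no push at all.

| flask | starting material | coupling partner | target | time |
|---|---|---|---|---|
| Thursday's | 50.0 mM | 55.0 mM |  |  |
| Tuesday's | 20.0 mM | 25.0 mM |  |  |
| Wednesday's | 50.0 mM | 83.0 mM |  |  |
| Saturday's | 50.0 mM | 55.0 mM | 25.0 mM |  |
| Friday's | 50.0 mM | 55.0 mM |  | 680 s |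

- Thursday's run (time / s: [target] / mM): 9.7: 5.68; 29: 11.50; 56: 15.57; 89: 17.84; 130: 19.32; 170: 19.35
- Tuesday's run (time / s: [target] / mM): 9.7: 0.50; 29: 1.30; 56: 1.83; 89: 2.45; 130: 2.46; 170: 3.21
- Wednesday's run (time / s: [target] / mM): 9.7: 11.74; 29: 21.22; 56: 26.69; 89: 29.29; 130: 30.58; 170: 31.02
- Saturday's run (time / s: [target] / mM): 9.7: 30.87; 29: 37.01; 56: 40.78; 89: 42.96; 130: 44.26; 170: 44.89

(scatter of a reading: 0.2 mM)

- Overall: starting material + coupling partner -> target.
- Constant volume, constant temperature.
- "The second partner" is coupling partner.
- An order is taken over about fifteen percent of the charge, up and down.

* reaction order in [coupling partner] at the outset, round the charge of the Thursday's run, defined at two percent of the starting material turned into target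
* reaction order in [starting material] at the outset, round the charge of the Thursday's run, defined at two percent of the starting material turned into target (one fixed amount of target, the same in the runs compared)
* target in the Friday's run at 680 s, as a share of the starting material charged

I therefore treated the curve as a first-order approach and carried one quantity, the stall constant τ: the final c(target) made, divided by the first slope. For Thursday's run it read 33.0 s. The bench rule says such an approach is finished after 5 time constants. The last reading of Thursday's run stood at 5.14 of them, so the rule counted that curve as finished; this was my estimate from a single constant, not a reading of the tail.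

The border showed in the other charges. Wednesday's run read 25.6 s, shorter than Thursday's. Tuesday's run gave roughly 62.3 s, so its last reading came at 2.73 constants, short of the rule. The constant belongs to a charge and does not travel.

Friday's charge is Thursday's, and its 680 s is 20.6 constants. I took the mean net plateau of Thursday's and Saturday's runs and reckoned 39.2 %.

The forecast gave orders of 1.95 in coupling partner and 1 in starting material, and 40 % for Friday's run, holding that “the active species dies with time”.

The flask gave 2.1, 1.0 and 40.5 %.

    starting material + 2 coupling partner → target + coupling partner (4.900 L² mol⁻² s⁻¹)
    starting material → decomposed substrate (0.008370 s⁻¹)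
    coupling partner → lost reagent (0.003270 s⁻¹)

The constant held for the early curve on Thursday's charge: τ puts a quarter of the starting material as target at 34.3 s, and the simulated time is 32.9 s. Wednesday's own constant puts half at 42.0 s, against 44.5 s. At the end of the curve my 39.2 % for Friday's run lay 1.3 percentage points below the flask's figure, which is 0.645 mM of target, more than the scatter. The stall itself came in part from the conversion of starting material into decomposed substrate: Friday's run without that step gave 55.9 %, against 40.5 % with it.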